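**Plan**

- Retrosynthesis: the angelates come off first (C3–O and C6–O, then C8–O). The ring bond C7–C8 is cut next: C8 is a carbinol carbon between the C9 ketone and C7, and C7 carries the isopropenyl group C11(=C12)C13, so C9(=O)–C8(OH)–C7–C11=C12 is the retron of a γ-allylation of a C8 glyoxal by a C12-borylated 2-methylallyl unit. The two cis-fused epoxide rings (C1/C10, C4/C5) stay in the open chain and pre-bend it.
- Further cuts: C11–C12 and C7=C11 (Negishi coupling, iodo-olefination), C8–C9 (alkoxymethyllithium on a C9 Weinreb amide), C9–O/C1=C10 (methacrylate ring-closing metathesis to a temporary 5,6-dihydropyran-2-one ring), C2–C3 (allylboration), C3–C4 (formylation of a (Z)-alkenyl iodide), C4–I (hydroalumination–iodination of a C4≡C5 propargylic diol made from glyceraldehyde acetonide by alkyne homologation).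
- Forward: C5–C7 from the chiral pool → C4≡C5 alkyne → (Z)-alkenyl iodide → (Z)-enal → C3 carbinol → 4,5-epoxide → six-membered lactone ring (C3–O–C9, C1=C10 forced Z) → 1,10-epoxide → lactone opened and C8 added → (Z)-iodoalkene at C7=C11 → (Z)-allylboronate at C12 → ten-membered ring closed at C7–C8 → C8 angelate, desilylation, C3 and C6 angelates.
- Stereochemistry: C6 is bought; the Z geometry of C4=C5 comes from hydroxyl-directed anti hydroalumination; C3 is set by chiral phosphoric acid catalysis; C4/C5 follow from C3–OH-directed epoxidation under A(1,3) strain (reinforced by C6–OSi); C1/C10 from conjugate epoxidation anti to the C3 substituent on the lactone ring; C7 and C8 arise together in the ring closure.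

Key step: step 20

Remark: positions are given in germacrane numbering of the target (C7 carries the isopropenyl group C11(=C12)C13, then C8 (O-angelate), C9 (C=O), C10 (epoxide, methyl C15), C1 (epoxide CH), C2 (CH2), C3 (O-angelate), C4 (epoxide, methyl C14), C5 (epoxide CH), C6 (O-angelate)); systematic names of open-chain intermediates carry their own locants.

Assumption: (S)-glyceraldehyde acetonide is taken as commercial, and the (S)-configured phosphoric acid of step 7 is taken to direct Si-face attack on the enal, by analogy with the Re-face attack reported for the (R)-acid on aryl and alkenyl aldehydes; if a first batch shows the opposite sense, the (R)-acid is used.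

**Step 1**
Reactants: 1 (S)-2,2-dimethyl-1,3-dioxolane-4-carbaldehyde
Product: 3 (4R)-4-(2,2-dibromoethenyl)-2,2-dimethyl-1,3-dioxolane, via (dibromomethylidene)triphenylphosphorane 2 (not isolated)
Conditions: PPh3 (4 equiv), CBr4 (2 equiv), CH2Cl2, 0 °C; then 1, 0 °C
Reagents that add atoms: carbon tetrabromide, BrC(Br)(Br)Br
Why: Ramirez dibromo-olefination (first stage of the Corey–Fuchs sequence) converts the aldehyde into the 1,1-dibromoalkene under non-basic conditions that should not epimerise the α-alkoxy aldehyde; the C6 stereocentre comes with 1.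

**Step 2**
Reactants: 3 (4R)-4-(2,2-dibromoethenyl)-2,2-dimethyl-1,3-dioxolane
Product: 5 (4R)-2,2-dimethyl-4-(prop-1-yn-1-yl)-1,3-dioxolane, via lithium alkynide 4 (not isolated)
Conditions: n-BuLi (2.1 equiv), THF, −78 °C; then MeI, −78 °C → rt
Reagents that add atoms: iodomethane, CI
Why: Corey–Fuchs alkyne synthesis; dehydrobromination and bromine–lithium exchange give the lithium alkynide, which is C-methylated in the same flask and so brings in C14 on the C4≡C5 triple bond.

**Step 3**
Reactants: 5 (4R)-2,2-dimethyl-4-(prop-1-yn-1-yl)-1,3-dioxolane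
Product: 6 (2R)-pent-3-yne-1,2-diol
Conditions: AcOH/H2O (4:1), 40 °C
Reagents that add atoms: none
Why: acid-catalysed acetal hydrolysis is placed here, before any epoxide exists, and frees the propargylic hydroxyl that directs the next step.

**Step 4**
Reactants: 6 (2R)-pent-3-yne-1,2-diol
Product: 8 (2R,3Z)-4-iodopent-3-ene-1,2-diol, via cyclic alkenylaluminate 7 (not isolated)
Conditions: NaAlH2(OCH2CH2OMe)2 (3 equiv), THF, 0 °C → rt; EtOAc, 0 °C; then I2, THF, −78 → 0 °C; aq. Na2S2O3
Reagents that add atoms: iodine, II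
Why: hydroxyl-directed trans-hydroalumination of the propargylic alcohol delivers hydride to C5 and aluminium to C4 within a five-membered oxa-aluminacycle, and iodinolysis with retention (the classical route to (Z)-3-iodo allylic alcohols) places iodine, the later attachment point of C3, cis to C6.

**Step 5**
Reactants: 8 (2R,3Z)-4-iodopent-3-ene-1,2-diol
Product: 9 (2R,3Z)-4-iodo-1,2-bis(triethylsilyloxy)pent-3-ene
Conditions: Et3SiCl, imidazole, CH2Cl2, 0 °C → rt
Reagents that add atoms: chlorotriethylsilane, CC[Si](Cl)(CC)CC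
Why: silyl ether formation gives two base-stable triethylsilyl ethers, the secondary one as a bulky non-directing group at C6 and the primary one as the latent C7 aldehyde.

**Step 6**
Reactants: 9 (2R,3Z)-4-iodo-1,2-bis(triethylsilyloxy)pent-3-ene
Product: 11 (2Z,4R)-2-methyl-4,5-bis(triethylsilyloxy)pent-2-enal, via alkenyllithium 10 (not isolated)
Conditions: t-BuLi (2.1 equiv), Et2O, −78 °C; DMF, −78 → 0 °C; aq. NH4Cl
Reagents that add atoms: N,N-dimethylformamide, CN(C)C=O
Why: iodine–lithium exchange and formylation of the alkenyllithium with DMF proceed with retention of alkene geometry, so the formyl carbon (C3) ends up cis to C6.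

**Step 7**
Reactants: 11 (2Z,4R)-2-methyl-4,5-bis(triethylsilyloxy)pent-2-enal; 12 allylboronic acid pinacol ester
Product: 13 (4S,5Z,7R)-5-methyl-7,8-bis(triethylsilyloxy)octa-1,5-dien-4-ol
Conditions: (S)-TRIP [(S)-3,3′-bis(2,4,6-triisopropylphenyl)-1,1′-binaphthyl-2,2′-diyl hydrogen phosphate] (5 mol %), toluene, −30 °C
Reagents that add atoms: none
Why: chiral Brønsted acid-catalysed allylboration through a six-membered chair sets C3 by catalyst control (Si-face attack expected), and the mild, nearly neutral conditions should not isomerise the (Z)-enal.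

**Step 8**
Reactants: 13 (4S,5Z,7R)-5-methyl-7,8-bis(triethylsilyloxy)octa-1,5-dien-4-ol
Product: 14 (4S,5R,6S,7S)-5,6-epoxy-5-methyl-7,8-bis(triethylsilyloxy)oct-1-en-4-ol
Conditions: mCPBA, CH2Cl2, −20 → 0 °C
Reagents that add atoms: 3-chloroperoxybenzoic acid, OOC(=O)c1cccc(Cl)c1
Why: hydroxyl-directed peracid epoxidation; A(1,3) strain in the (Z)-alkene holds H3 and H6 in the alkene plane, so oxygen is delivered syn to the C3 hydroxyl (threo) and anti to the C6 silyloxy group, which sets C4 and C5 together, while the trisubstituted allylic alkene reacts far faster than the terminal vinyl group.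

**Step 9**
Reactants: 14 (4S,5R,6S,7S)-5,6-epoxy-5-methyl-7,8-bis(triethylsilyloxy)oct-1-en-4-ol; 15 methacrylic anhydride
Product: 16 (4S,5R,6S,7S)-5,6-epoxy-5-methyl-7,8-bis(triethylsilyloxy)oct-1-en-4-yl 2-methylprop-2-enoate
Conditions: Et3N, DMAP (10 mol %), CH2Cl2, 0 °C → rt
Reagents that add atoms: none
Why: DMAP-catalysed esterification of the secondary alcohol brings in C9, C10 and C15 as a methacrylate tether.

**Step 10**
Reactants: 16 (4S,5R,6S,7S)-5,6-epoxy-5-methyl-7,8-bis(triethylsilyloxy)oct-1-en-4-yl 2-methylprop-2-enoate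
Product: 17 (6S)-3-methyl-6-{(2R,3S)-2-methyl-3-[(1S)-1,2-bis(triethylsilyloxy)ethyl]oxiran-2-yl}-5,6-dihydro-2H-pyran-2-one
Conditions: second-generation Grubbs catalyst RuCl2(=CHPh)(H2IMes)(PCy3) (5 mol %), CH2Cl2 (5 mM), 40 °C
Reagents that add atoms: none
Why: ring-closing metathesis of the methacrylate with the terminal alkene gives the 3-methyl-5,6-dihydropyran-2-one, a temporary ring in which C1=C10 can only be Z and C3–O is protected.

**Step 11**
Reactants: 17 (6S)-3-methyl-6-{(2R,3S)-2-methyl-3-[(1S)-1,2-bis(triethylsilyloxy)ethyl]oxiran-2-yl}-5,6-dihydro-2H-pyran-2-one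
Product: 18 (1R,4S,6R)-1-methyl-4-{(2R,3S)-2-methyl-3-[(1S)-1,2-bis(triethylsilyloxy)ethyl]oxiran-2-yl}-3,7-dioxabicyclo[4.1.0]heptan-2-one
Conditions: t-BuOOH (in decane), n-BuLi, THF, −78 → 0 °C
Reagents that add atoms: tert-butyl hydroperoxide, CC(C)(C)OO
Why: nucleophilic (Weitz–Scheffer-type) epoxidation with lithium tert-butyl peroxide; axial conjugate addition to C1 anti to the pseudo-equatorial C3 substituent of the half-chair lactone, followed by closure of the enolate, sets C1 and C10, and the ring enforces the cis-epoxide.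

**Step 12**
Reactants: 18 (1R,4S,6R)-1-methyl-4-{(2R,3S)-2-methyl-3-[(1S)-1,2-bis(triethylsilyloxy)ethyl]oxiran-2-yl}-3,7-dioxabicyclo[4.1.0]heptan-2-one
Product: 19 (2R,3R,5S,6R,7S,8S)-2,3:6,7-diepoxy-5-hydroxy-N-methoxy-N,2,6-trimethyl-8,9-bis(triethylsilyloxy)nonanamide
Conditions: MeNH(OMe)·HCl, i-PrMgCl, THF, −20 → 0 °C
Reagents that add atoms: N,O-dimethylhydroxylamine hydrochloride, CNOC.Cl
Why: aminolysis of the lactone with the magnesium amide opens the temporary ring, frees the C3 hydroxyl and turns C9 into a Weinreb amide.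

**Step 13**
Reactants: 19 (2R,3R,5S,6R,7S,8S)-2,3:6,7-diepoxy-5-hydroxy-N-methoxy-N,2,6-trimethyl-8,9-bis(triethylsilyloxy)nonanamide
Product: 20 (2R,3R,5S,6S,7S,8S)-2,3:6,7-diepoxy-N-methoxy-N,2,6-trimethyl-5,8,9-tris(triethylsilyloxy)nonanamide
Conditions: Et3SiOTf, 2,6-lutidine, CH2Cl2, −78 → 0 °C
Reagents that add atoms: triethylsilyl trifluoromethanesulfonate, CC[Si](CC)(CC)OS(=O)(=O)C(F)(F)F
Why: silylation with the silyl triflate protects the hindered C3 hydroxyl before relactonisation can occur (the descriptor at the epoxide carbon changes only because of CIP ranking).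

**Step 14**
Reactants: 21 4-methoxybenzyl alcohol; 22 tributyl(iodomethyl)stannane
Product: 24 tributyl{[(4-methoxybenzyl)oxy]methyl}stannane, via sodium 4-methoxybenzyl oxide 23 (not isolated)
Conditions: NaH, THF/DMF, 0 °C; then 22, rt
Reagents that add atoms: none
Why: Williamson ether synthesis at the iodomethyl carbon gives the α-alkoxymethylstannane that serves as a hydroxymethyl anion precursor.

**Step 15**
Reactants: 20 (2R,3R,5S,6S,7S,8S)-2,3:6,7-diepoxy-N-methoxy-N,2,6-trimethyl-5,8,9-tris(triethylsilyloxy)nonanamide; 24 tributyl{[(4-methoxybenzyl)oxy]methyl}stannane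
Product: 26 (3R,4R,6S,7S,8S,9S)-3,4:7,8-diepoxy-1-[(4-methoxybenzyl)oxy]-3,7-dimethyl-6,9,10-tris(triethylsilyloxy)decan-2-one, via [(4-methoxybenzyl)oxy]methyllithium 25 (not isolated)
Conditions: 24, n-BuLi, THF, −78 °C; then 20, −78 °C; aq. NH4Cl
Reagents that add atoms: none
Why: tin–lithium exchange and Weinreb ketone synthesis; the alkoxymethyllithium adds once to the amide (stable chelate) and installs C8 at the alcohol oxidation level next to the C9 ketone.

**Step 16**
Reactants: 26 (3R,4R,6S,7S,8S,9S)-3,4:7,8-diepoxy-1-[(4-methoxybenzyl)oxy]-3,7-dimethyl-6,9,10-tris(triethylsilyloxy)decan-2-one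
Product: 27 (2R,3S,4S,5S,7R,8R)-3,4:7,8-diepoxy-10-[(4-methoxybenzyl)oxy]-4,8-dimethyl-9-oxo-2,5-bis(triethylsilyloxy)decanal
Conditions: (COCl)2, DMSO, CH2Cl2, −78 → −40 °C; Et3N, −78 → 0 °C
Reagents that add atoms: none
Why: under Swern conditions a primary triethylsilyl ether is converted directly into the aldehyde while secondary triethylsilyl ethers survive, which unmasks C7 without a separate deprotection.

**Step 17**
Reactants: 27 (2R,3S,4S,5S,7R,8R)-3,4:7,8-diepoxy-10-[(4-methoxybenzyl)oxy]-4,8-dimethyl-9-oxo-2,5-bis(triethylsilyloxy)decanal; 28 ethyltriphenylphosphonium iodide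
Product: 32 (3R,4R,6S,7S,8S,9S,10Z)-3,4:7,8-diepoxy-11-iodo-1-[(4-methoxybenzyl)oxy]-3,7-dimethyl-6,9-bis(triethylsilyloxy)dodec-10-en-2-one, via ethylidene(triphenyl)phosphorane 29 (not isolated), via (1-iodoethyl)triphenylphosphonium iodide 30 (not isolated), via (1-iodoethylidene)triphenylphosphorane 31 (not isolated)
Conditions: 28, n-BuLi, THF, 0 °C; I2, −78 °C; NaN(SiMe3)2, −20 °C; then 27, −78 → −20 °C
Reagents that add atoms: iodine, II
Why: Stork–Zhao iodo-olefination (Wittig reaction of the α-iodo ylide) at the aldehyde should give the (Z)-2-iodoalkene, with iodine, the later C12 attachment point, cis to C6; the hindered C9 ketone flanked by a quaternary carbon should not react at −78 °C.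

**Step 18**
Reactants: 32 (3R,4R,6S,7S,8S,9S,10Z)-3,4:7,8-diepoxy-11-iodo-1-[(4-methoxybenzyl)oxy]-3,7-dimethyl-6,9-bis(triethylsilyloxy)dodec-10-en-2-one
Product: 33 (3R,4R,6S,7S,8S,9S,10Z)-3,4:7,8-diepoxy-1-hydroxy-11-iodo-3,7-dimethyl-6,9-bis(triethylsilyloxy)dodec-10-en-2-one
Conditions: DDQ, CH2Cl2/pH 7 buffer (10:1), 0 °C
Reagents that add atoms: none
Why: oxidative cleavage of the 4-methoxybenzyl ether frees the C8 hydroxyl under neutral conditions; it is done before boron is introduced because allylboronates would react with DDQ.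

**Step 19**
Reactants: 33 (3R,4R,6S,7S,8S,9S,10Z)-3,4:7,8-diepoxy-1-hydroxy-11-iodo-3,7-dimethyl-6,9-bis(triethylsilyloxy)dodec-10-en-2-one; 34 2-(iodomethyl)-4,4,5,5-tetramethyl-1,3,2-dioxaborolane
Product: 36 (3R,4R,6S,7S,8S,9S,10Z)-3,4:7,8-diepoxy-1-hydroxy-3,7,11-trimethyl-12-(4,4,5,5-tetramethyl-1,3,2-dioxaborolan-2-yl)-6,9-bis(triethylsilyloxy)dodec-10-en-2-one, via (pinacolboryl)methylzinc iodide 35 (not isolated)
Conditions: 34, Zn dust, THF, rt; then 33, Pd(PPh3)4 (5 mol %), THF, rt → 40 °C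
Reagents that add atoms: none
Why: Negishi coupling of the alkenyl iodide with the (boryl)methylzinc reagent at zerovalent palladium proceeds with retention of alkene geometry and gives the (Z)-γ-substituted 2-methylallylboronate with C12–B cis to C6.

**Step 20**
Reactants: 36 (3R,4R,6S,7S,8S,9S,10Z)-3,4:7,8-diepoxy-1-hydroxy-3,7,11-trimethyl-12-(4,4,5,5-tetramethyl-1,3,2-dioxaborolan-2-yl)-6,9-bis(triethylsilyloxy)dodec-10-en-2-one
Product: 38 (1R,3S,4S,5S,6S,7R,8S,10R)-1,10:4,5-diepoxy-8-hydroxy-3,6-bis(triethylsilyloxy)germacr-11(12)-en-9-one, via C8 glyoxal 37 (not isolated)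
Conditions: Dess–Martin periodinane, NaHCO3, CH2Cl2 (2 mM), 0 °C → rt; aq. NaHCO3 work-up
Reagents that add atoms: none
Why: Proposed new method: Dess–Martin oxidation turns the primary α-ketol into the C8 glyoxal 37, and C7, the γ-carbon of the tethered (Z)-allylboronate, then adds to this very electrophilic formyl group through a closed six-membered chair (Zimmerman–Traxler) transition state with allyl transposition, which creates the C11=C12 isopropenyl group and, after hydrolysis of the borate on work-up, the C8 hydroxyl next to the C9 ketone. The closest known reaction types are the intermolecular allylboration of aldehydes with (Z)-γ-substituted allylboronates (syn-selective), intramolecular allylborations that form five- to seven-membered rings, and the chromium- or zinc-mediated intramolecular allylations that close ten-membered germacrane rings at a bond to C7; a thermal boron version to a ten-membered ring is not established. The ten-membered carbocycle is closed by C7–C8 bond formation in a 10-exo-trig attack on the formyl carbon (SE2′ at the allyl unit), helped by three cis elements (two cis-epoxides, one Z-alkene) that fold the chain. C8 is set by the chair: the Z geometry puts C6 pseudo-axial and C9 equatorial, which gives the 7,8-syn relationship of the target (C8–O cis to the isopropenyl group on the ring); C7 is set by C6, because A(1,3) strain with C12 holds H6 in the alkene plane and the formyl group adds to the face anti to the bulky triethylsilyloxy group. The step needs chemo- and regioselectivity (formyl over the hindered C9 ketone, γ- over α-attack), both inherent to allylboration, configurational stability of the Z-allyl unit, which pinacol boronates have at room temperature, and ring closure over oligomerisation, secured by 2 mM concentration and by forming the aldehyde only in the presence of its partner. No reducing metal or Lewis acid is present, so the α,β-epoxy ketone and both epoxides should survive.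

**Step 21**
Reactants: 39 angelic acid
Product: 40 angelic 2,4,6-trichlorobenzoic anhydride
Conditions: 2,4,6-trichlorobenzoyl chloride, Et3N, toluene, 0 °C → rt; filtration, concentration
Reagents that add atoms: 2,4,6-trichlorobenzoyl chloride, O=C(Cl)c1c(Cl)cc(Cl)cc1Cl
Why: mixed anhydride formation (Yamaguchi reagent) from the triethylammonium carboxylate and the hindered acyl chloride, run without a nucleophilic catalyst so that the (Z)-geometry of the angeloyl group is kept; the anhydride is freed of the ammonium salt and used as the single acyl donor of steps 22 and 24.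

**Step 22**
Reactants: 38 (1R,3S,4S,5S,6S,7R,8S,10R)-1,10:4,5-diepoxy-8-hydroxy-3,6-bis(triethylsilyloxy)germacr-11(12)-en-9-one; 40 angelic 2,4,6-trichlorobenzoic anhydride
Product: 41 (1R,3S,4S,5S,6S,7R,8S,10R)-8-(angeloyloxy)-1,10:4,5-diepoxy-3,6-bis(triethylsilyloxy)germacr-11(12)-en-9-one
Conditions: 40 (1.5 equiv), Et3N, toluene, 60 °C
Reagents that add atoms: none
Why: Yamaguchi-type esterification without nucleophilic catalyst; the only free hydroxyl (C8) attacks the less hindered angeloyl carbonyl of the mixed anhydride, which should avoid angelate-to-tiglate isomerisation, while the silyl ethers keep C3 and C6 masked and exclude a transannular hemiketal.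

**Step 23**
Reactants: 41 (1R,3S,4S,5S,6S,7R,8S,10R)-8-(angeloyloxy)-1,10:4,5-diepoxy-3,6-bis(triethylsilyloxy)germacr-11(12)-en-9-one
Product: 42 (1R,3S,4R,5S,6S,7S,8S,10R)-8-(angeloyloxy)-1,10:4,5-diepoxy-3,6-dihydroxygermacr-11(12)-en-9-one
Conditions: Et3N·3HF, MeCN/THF, rt
Reagents that add atoms: none
Why: fluoride-mediated desilylation removes both triethylsilyl ethers under weakly acidic, non-basic conditions that tolerate the epoxides and the angelate and should not epimerise C8 (descriptor changes at C4 and C7 are CIP ranking only).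

**Step 24**
Reactants: 42 (1R,3S,4R,5S,6S,7S,8S,10R)-8-(angeloyloxy)-1,10:4,5-diepoxy-3,6-dihydroxygermacr-11(12)-en-9-one; 40 angelic 2,4,6-trichlorobenzoic anhydride
Product: 43 (1R,3S,4R,5S,6S,7S,8S,10R)-3,6,8-tris(angeloyloxy)-1,10:4,5-diepoxygermacr-11(12)-en-9-one (CNP0154187.1)
Conditions: 40 (4 equiv), Et3N, toluene, 80 °C
Reagents that add atoms: none
Why: the same Yamaguchi-type esterification, again without nucleophilic catalyst, should acylate the two remaining secondary hydroxyls (C3 and C6) with retention of the angelate geometry and without touching a stereocentre.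

**Compound list**

1 | (S)-2,2-dimethyl-1,3-dioxolane-4-carbaldehyde ((S)-glyceraldehyde acetonide) | O=C[C@@H]1COC(C)(C)O1 | starting material
2 | (dibromomethylidene)triphenylphosphorane | BrC(Br)=P(c1ccccc1)(c1ccccc1)c1ccccc1 | intermediate
3 | (4R)-4-(2,2-dibromoethenyl)-2,2-dimethyl-1,3-dioxolane | BrC(Br)=C[C@@H]1COC(C)(C)O1 | intermediate
4 | lithium alkynide from 3 (lithium [(4R)-2,2-dimethyl-1,3-dioxolan-4-yl]ethynide) | [Li]C#C[C@@H]1COC(C)(C)O1 | intermediate
5 | (4R)-2,2-dimethyl-4-(prop-1-yn-1-yl)-1,3-dioxolane | CC#C[C@@H]1COC(C)(C)O1 | intermediate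
6 | (2R)-pent-3-yne-1,2-diol | CC#C[C@@H](O)CO | intermediate
7 | cyclic alkenylaluminate from 6 (five-membered oxa-aluminacycle, aluminium on C4 cis to C6, sodium salt; primary hydroxyl drawn as its sodium alkoxide) | C/C1=C/[C@H](C[O-])O[Al-]1(OCCOC)OCCOC.[Na+].[Na+] | intermediate
8 | (2R,3Z)-4-iodopent-3-ene-1,2-diol | C/C(I)=C/[C@@H](O)CO | intermediate
9 | (2R,3Z)-4-iodo-1,2-bis(triethylsilyloxy)pent-3-ene | C/C(I)=C/[C@@H](O[Si](CC)(CC)CC)CO[Si](CC)(CC)CC | intermediate
10 | alkenyllithium from 9 (lithium in place of iodine, cis to C6) | [Li]/C(C)=C\[C@@H](O[Si](CC)(CC)CC)CO[Si](CC)(CC)CC | intermediate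
11 | (2Z,4R)-2-methyl-4,5-bis(triethylsilyloxy)pent-2-enal | O=C/C(C)=C\[C@@H](O[Si](CC)(CC)CC)CO[Si](CC)(CC)CC | intermediate
12 | allylboronic acid pinacol ester | C=CCB1OC(C)(C)C(C)(C)O1 | starting material
13 | (4S,5Z,7R)-5-methyl-7,8-bis(triethylsilyloxy)octa-1,5-dien-4-ol | C=CC[C@H](O)/C(C)=C\[C@@H](O[Si](CC)(CC)CC)CO[Si](CC)(CC)CC | intermediate
14 | (4S,5R,6S,7S)-5,6-epoxy-5-methyl-7,8-bis(triethylsilyloxy)oct-1-en-4-ol | C=CC[C@H](O)[C@@]1(C)O[C@H]1[C@@H](O[Si](CC)(CC)CC)CO[Si](CC)(CC)CC | intermediate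
15 | methacrylic anhydride | CC(=C)C(=O)OC(=O)C(C)=C | starting material
16 | (4S,5R,6S,7S)-5,6-epoxy-5-methyl-7,8-bis(triethylsilyloxy)oct-1-en-4-yl 2-methylprop-2-enoate | C=CC[C@H](OC(=O)C(C)=C)[C@@]1(C)O[C@H]1[C@@H](O[Si](CC)(CC)CC)CO[Si](CC)(CC)CC | intermediate
17 | (6S)-3-methyl-6-{(2R,3S)-2-methyl-3-[(1S)-1,2-bis(triethylsilyloxy)ethyl]oxiran-2-yl}-5,6-dihydro-2H-pyran-2-one | O=C1C(C)=CC[C@H](O1)[C@@]2(C)O[C@H]2[C@@H](O[Si](CC)(CC)CC)CO[Si](CC)(CC)CC | intermediate
18 | (1R,4S,6R)-1-methyl-4-{(2R,3S)-2-methyl-3-[(1S)-1,2-bis(triethylsilyloxy)ethyl]oxiran-2-yl}-3,7-dioxabicyclo[4.1.0]heptan-2-one | O=C1[C@]3(C)O[C@@H]3C[C@H](O1)[C@@]2(C)O[C@H]2[C@@H](O[Si](CC)(CC)CC)CO[Si](CC)(CC)CC | intermediate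
19 | (2R,3R,5S,6R,7S,8S)-2,3:6,7-diepoxy-5-hydroxy-N-methoxy-N,2,6-trimethyl-8,9-bis(triethylsilyloxy)nonanamide | CON(C)C(=O)[C@]1(C)O[C@@H]1C[C@H](O)[C@@]2(C)O[C@H]2[C@@H](O[Si](CC)(CC)CC)CO[Si](CC)(CC)CC | intermediate
20 | (2R,3R,5S,6S,7S,8S)-2,3:6,7-diepoxy-N-methoxy-N,2,6-trimethyl-5,8,9-tris(triethylsilyloxy)nonanamide | CON(C)C(=O)[C@]1(C)O[C@@H]1C[C@H](O[Si](CC)(CC)CC)[C@@]2(C)O[C@H]2[C@@H](O[Si](CC)(CC)CC)CO[Si](CC)(CC)CC | intermediate
21 | 4-methoxybenzyl alcohol | COc1ccc(CO)cc1 | starting material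
22 | tributyl(iodomethyl)stannane | CCCC[Sn](CI)(CCCC)CCCC | starting material
23 | sodium 4-methoxybenzyl oxide | [Na+].[O-]Cc1ccc(OC)cc1 | intermediate
24 | tributyl{[(4-methoxybenzyl)oxy]methyl}stannane | CCCC[Sn](CCCC)(CCCC)COCc1ccc(OC)cc1 | intermediate
25 | [(4-methoxybenzyl)oxy]methyllithium | [Li]COCc1ccc(OC)cc1 | intermediate
26 | (3R,4R,6S,7S,8S,9S)-3,4:7,8-diepoxy-1-[(4-methoxybenzyl)oxy]-3,7-dimethyl-6,9,10-tris(triethylsilyloxy)decan-2-one | COc1ccc(COCC(=O)[C@]2(C)O[C@@H]2C[C@H](O[Si](CC)(CC)CC)[C@@]3(C)O[C@H]3[C@@H](O[Si](CC)(CC)CC)CO[Si](CC)(CC)CC)cc1 | intermediate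
27 | (2R,3S,4S,5S,7R,8R)-3,4:7,8-diepoxy-10-[(4-methoxybenzyl)oxy]-4,8-dimethyl-9-oxo-2,5-bis(triethylsilyloxy)decanal | COc1ccc(COCC(=O)[C@]2(C)O[C@@H]2C[C@H](O[Si](CC)(CC)CC)[C@@]3(C)O[C@H]3[C@@H](O[Si](CC)(CC)CC)C=O)cc1 | intermediate
28 | ethyltriphenylphosphonium iodide | CC[P+](c1ccccc1)(c1ccccc1)c1ccccc1.[I-] | starting material
29 | ethylidene(triphenyl)phosphorane | CC=P(c1ccccc1)(c1ccccc1)c1ccccc1 | intermediate
30 | (1-iodoethyl)triphenylphosphonium iodide | CC(I)[P+](c1ccccc1)(c1ccccc1)c1ccccc1.[I-] | intermediate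
31 | (1-iodoethylidene)triphenylphosphorane | CC(I)=P(c1ccccc1)(c1ccccc1)c1ccccc1 | intermediate
32 | (3R,4R,6S,7S,8S,9S,10Z)-3,4:7,8-diepoxy-11-iodo-1-[(4-methoxybenzyl)oxy]-3,7-dimethyl-6,9-bis(triethylsilyloxy)dodec-10-en-2-one | C/C(I)=C/[C@H](O[Si](CC)(CC)CC)[C@@H]1O[C@]1(C)[C@@H](O[Si](CC)(CC)CC)C[C@H]2O[C@@]2(C)C(=O)COCc1ccc(OC)cc1 | intermediate
33 | (3R,4R,6S,7S,8S,9S,10Z)-3,4:7,8-diepoxy-1-hydroxy-11-iodo-3,7-dimethyl-6,9-bis(triethylsilyloxy)dodec-10-en-2-one | C/C(I)=C/[C@H](O[Si](CC)(CC)CC)[C@@H]1O[C@]1(C)[C@@H](O[Si](CC)(CC)CC)C[C@H]2O[C@@]2(C)C(=O)CO | intermediate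
34 | 2-(iodomethyl)-4,4,5,5-tetramethyl-1,3,2-dioxaborolane | ICB1OC(C)(C)C(C)(C)O1 | starting material
35 | (pinacolboryl)methylzinc iodide | I[Zn]CB1OC(C)(C)C(C)(C)O1 | intermediate
36 | (3R,4R,6S,7S,8S,9S,10Z)-3,4:7,8-diepoxy-1-hydroxy-3,7,11-trimethyl-12-(4,4,5,5-tetramethyl-1,3,2-dioxaborolan-2-yl)-6,9-bis(triethylsilyloxy)dodec-10-en-2-one | C/C(CB1OC(C)(C)C(C)(C)O1)=C/[C@H](O[Si](CC)(CC)CC)[C@@H]2O[C@]2(C)[C@@H](O[Si](CC)(CC)CC)C[C@H]3O[C@@]3(C)C(=O)CO | intermediate
37 | (3R,4R,6S,7S,8S,9S,10Z)-3,4:7,8-diepoxy-3,7,11-trimethyl-2-oxo-12-(4,4,5,5-tetramethyl-1,3,2-dioxaborolan-2-yl)-6,9-bis(triethylsilyloxy)dodec-10-enal (C8 glyoxal) | C/C(CB1OC(C)(C)C(C)(C)O1)=C/[C@H](O[Si](CC)(CC)CC)[C@@H]2O[C@]2(C)[C@@H](O[Si](CC)(CC)CC)C[C@H]3O[C@@]3(C)C(=O)C=O | intermediate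
38 | (1R,3S,4S,5S,6S,7R,8S,10R)-1,10:4,5-diepoxy-8-hydroxy-3,6-bis(triethylsilyloxy)germacr-11(12)-en-9-one | C=C(C)[C@H]1[C@H](O[Si](CC)(CC)CC)[C@@H]2O[C@]2(C)[C@@H](O[Si](CC)(CC)CC)C[C@H]2O[C@@]2(C)C(=O)[C@H]1O | intermediate
39 | angelic acid ((Z)-2-methylbut-2-enoic acid) | C/C=C(/C)C(=O)O | starting material
40 | angelic 2,4,6-trichlorobenzoic anhydride | C/C=C(/C)C(=O)OC(=O)c1c(Cl)cc(Cl)cc1Cl | intermediate
41 | (1R,3S,4S,5S,6S,7R,8S,10R)-8-(angeloyloxy)-1,10:4,5-diepoxy-3,6-bis(triethylsilyloxy)germacr-11(12)-en-9-one | C=C(C)[C@H]1[C@H](O[Si](CC)(CC)CC)[C@@H]2O[C@]2(C)[C@@H](O[Si](CC)(CC)CC)C[C@H]2O[C@@]2(C)C(=O)[C@H]1OC(=O)/C(C)=C\C | intermediate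
42 | (1R,3S,4R,5S,6S,7S,8S,10R)-8-(angeloyloxy)-1,10:4,5-diepoxy-3,6-dihydroxygermacr-11(12)-en-9-one | C=C(C)[C@H]1[C@H](O)[C@@H]2O[C@]2(C)[C@@H](O)C[C@H]2O[C@@]2(C)C(=O)[C@H]1OC(=O)/C(C)=C\C | intermediate
43 | (1R,3S,4R,5S,6S,7S,8S,10R)-3,6,8-tris(angeloyloxy)-1,10:4,5-diepoxygermacr-11(12)-en-9-one (CNP0154187.1) | C=C(C)[C@H]1[C@H](OC(=O)/C(C)=C\C)[C@@H]2O[C@]2(C)[C@@H](OC(=O)/C(C)=C\C)C[C@H]2O[C@@]2(C)C(=O)[C@H]1OC(=O)/C(C)=C\C | target

**Step count and risks**

Total step count: 24. Longest linear sequence: 22 (steps 1–13, 15–20 and 22–24; step 14 makes the stannane 24 and step 21 the mixed anhydride 40).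

Steps most likely to fail:

1. Step 20 (ring closure). The chain may oligomerise instead of closing, or close through a boat-like transition state or after loss of the Z geometry, which would give the wrong relative configuration at C7/C8. Fallback with known chemistry, setting out from 32 and coming back at 38: a Stille coupling of 32 with (tributylstannyl)methanol (Pd(PPh3)4, toluene, 80 °C) would give the (Z)-allylic alcohol F1, and Corey–Kim chlorination (N-chlorosuccinimide, Me2S, CH2Cl2, −20 °C) the allylic chloride F2. DDQ would then free the α-ketol F3, and Dess–Martin oxidation would give the chloro glyoxal F4. F4 would be closed at high dilution by umpolung allylation with Pd(PPh3)4 and Et2Zn in THF (zerovalent palladium, allylzinc intermediate), the reaction type that is known to close ten-membered germacrane rings at a bond to C7. The equilibrating allylzinc reacts through a chair with C6 and C9 both equatorial, so the 7,8-anti ketol, the C8 epimer of 38 F5, is expected. Mitsunobu inversion with 4-nitrobenzoic acid (PPh3, DIAD) would give the 8-O-(4-nitrobenzoate) F6 with the C8 configuration of 38, and brief methanolysis (K2CO3, MeOH, 0 °C) returns to 38.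

2. Step 11 (lactone epoxidation). The peroxide may attack the lactone carbonyl, the base may deprotonate C2 and open the ring to a dienoate, or facial selectivity on the half-chair may be insufficient. Fallback with reagent control, setting out from 17 and coming back at 18: reduction with i-Bu2AlH (CH2Cl2, −78 °C) would give the (Z)-ene-1,5-diol F7. Sharpless asymmetric epoxidation of its primary allylic alcohol (Ti(OiPr)4, L-(+)-diethyl tartrate, t-BuOOH, 4 Å molecular sieves, CH2Cl2, −20 °C) would give the epoxy diol F8, and oxidative lactonisation (TEMPO cat., PhI(OAc)2, CH2Cl2) returns to 18.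

3. Step 17 (iodo-olefination beside the ketone). The basic ylide may enolise the α-alkoxy ketone, add to it, or epimerise the α-silyloxy aldehyde at C6. Fallback that makes the iodoalkene before the ketone exists, setting out from 20 and coming back at 33: Swern oxidation of 20 (conditions of step 16) would give the aldehyde Weinreb amide F9, and iodo-olefination with ylide 31, generated as in step 17, the (Z)-iodoalkene Weinreb amide F10, whose amide is inert to the ylide. MeMgBr (THF, 0 °C) does not exchange with the alkenyl iodide and would give the methyl ketone F11. Its enolate can form only on the methyl side (LiN(SiMe3)2, THF, −78 °C), and hydroxylation with 2-(phenylsulfonyl)-3-phenyloxaziridine (Davis oxidation) returns to 33, so steps 15, 16 and 18 are bypassed.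

**Further compounds**

F1 | step 20 | (Z)-allylic alcohol (CH2OH in place of the iodine of 32) | C/C(CO)=C/[C@H](O[Si](CC)(CC)CC)[C@@H]1O[C@]1(C)[C@@H](O[Si](CC)(CC)CC)C[C@H]2O[C@@]2(C)C(=O)COCc1ccc(OC)cc1
F2 | step 20 | (Z)-allylic chloride | C/C(CCl)=C/[C@H](O[Si](CC)(CC)CC)[C@@H]1O[C@]1(C)[C@@H](O[Si](CC)(CC)CC)C[C@H]2O[C@@]2(C)C(=O)COCc1ccc(OC)cc1
F3 | step 20 | α-ketol with allylic chloride | C/C(CCl)=C/[C@H](O[Si](CC)(CC)CC)[C@@H]1O[C@]1(C)[C@@H](O[Si](CC)(CC)CC)C[C@H]2O[C@@]2(C)C(=O)CO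
F4 | step 20 | chloro glyoxal | C/C(CCl)=C/[C@H](O[Si](CC)(CC)CC)[C@@H]1O[C@]1(C)[C@@H](O[Si](CC)(CC)CC)C[C@H]2O[C@@]2(C)C(=O)C=O
F5 | step 20 | C8 epimer of 38 | C=C(C)[C@H]1[C@H](O[Si](CC)(CC)CC)[C@@H]2O[C@]2(C)[C@@H](O[Si](CC)(CC)CC)C[C@H]2O[C@@]2(C)C(=O)[C@@H]1O
F6 | step 20 | 8-O-(4-nitrobenzoate) with the C8 configuration of 38 | C=C(C)[C@H]1[C@H](O[Si](CC)(CC)CC)[C@@H]2O[C@]2(C)[C@@H](O[Si](CC)(CC)CC)C[C@H]2O[C@@]2(C)C(=O)[C@H]1OC(=O)c3ccc(cc3)[N+](=O)[O-]
F7 | step 11 | (Z)-ene-1,5-diol from 17 | OC/C(C)=C\C[C@H](O)[C@@]1(C)O[C@H]1[C@@H](O[Si](CC)(CC)CC)CO[Si](CC)(CC)CC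
F8 | step 11 | epoxy diol | OC[C@]1(C)O[C@@H]1C[C@H](O)[C@@]2(C)O[C@H]2[C@@H](O[Si](CC)(CC)CC)CO[Si](CC)(CC)CC
F9 | step 17 | aldehyde Weinreb amide (C7 formyl in place of the CH2OSiEt3 group of 20) | CON(C)C(=O)[C@]1(C)O[C@@H]1C[C@H](O[Si](CC)(CC)CC)[C@@]2(C)O[C@H]2[C@@H](O[Si](CC)(CC)CC)C=O
F10 | step 17 | (Z)-iodoalkene Weinreb amide | C/C(I)=C/[C@H](O[Si](CC)(CC)CC)[C@@H]1O[C@]1(C)[C@@H](O[Si](CC)(CC)CC)C[C@H]2O[C@@]2(C)C(=O)N(C)OC
F11 | step 17 | methyl ketone (C8 as methyl) | C/C(I)=C/[C@H](O[Si](CC)(CC)CC)[C@@H]1O[C@]1(C)[C@@H](O[Si](CC)(CC)CC)C[C@H]2O[C@@]2(C)C(C)=O
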